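Everything rests on building ring F last. Ring F is a 1,4-bis(aryloxy)benzene whose C1 oxygen belongs to ring E and whose C4 oxygen, flanked by the C3 and C5 hydroxyls, belongs to ring G. Both oxygens are therefore carried into the key step as simple ethers: ring E's oxygen as an ethynyl ether on the methylated A–E pentamer, ring G's oxygen as the 4-aryloxy group of a 3-ethoxycyclobutenone on the methylated G–J tetramer. One thermal benzannulation joins F C1–C2 and F C5–C6, recloses F C4–C5 and aromatizes. Both partners grow from a single bromo dimer by Ullmann etherification; one BBr3 treatment then frees all twenty-six phenols.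

Key step: step 19

Assumption: 2,3,4-trimethoxyphenol, 3,4,5-trimethoxyphenol, 5-bromo-1,2,3-trimethoxybenzene and ethoxyacetylene (hexane solution) are taken as purchasable.

Naming: rings are lettered A (2,4,6-trioxygenated end) to J (3,4,5-trioxygenated end). In rings B, D, F and H, C1 takes the oxygen from the preceding ring and C4 carries the oxygen to the next. In rings C, E, G and I, C1 takes the oxygen from the preceding ring and C2 carries the oxygen to the next. "Methylated" means every oxygen not otherwise specified is a methyl ether. "A–E aryloxy" is the methylated pentamer bound through ring E C2–O, and "G–J aryloxy" is the methylated tetramer bound through ring G C1–O.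

Step 1
Reactants: 1 2,3,4-trimethoxyphenol
Product: 2 1,2,3-trimethoxy-4-(methoxymethoxy)benzene
Conditions: MOMCl, i-Pr2NEt, CH2Cl2, 0 °C to rt
Reagents that add atoms: chloromethyl methyl ether, COCCl
Why: Williamson-type O-alkylation with the reactive chloromethyl ether gives an acetal that masks the future ring C C2 oxygen and directs the next lithiation.

Step 2
Reactants: 2 1,2,3-trimethoxy-4-(methoxymethoxy)benzene
Product: 4 1-iodo-3,4,5-trimethoxy-2-(methoxymethoxy)benzene, via aryllithium 3 (not isolated)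
Conditions: n-BuLi, THF, 0 °C; then I2, THF, −78 °C to rt
Reagents that add atoms: iodine, II
Why: Directed ortho-metalation, in which the chelating methoxymethoxy group outranks methoxy so that only the hydrogen next to it is removed, followed by iodine quench, places the iodide at the future ring C C1 without regiochemical doubt.

Step 3
Reactants: 4 1-iodo-3,4,5-trimethoxy-2-(methoxymethoxy)benzene and 5 4-bromo-2,6-dimethoxyphenol
Product: 6 dimer bromide 5-bromo-1,3-dimethoxy-2-[3,4,5-trimethoxy-2-(methoxymethoxy)phenoxy]benzene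
Conditions: CuI (10 mol%), picolinic acid (20 mol%), K3PO4, DMSO, 80 °C, 4 in slight excess
Reagents that add atoms: none
Why: Ullmann-type CuI-catalysed O-arylation with a ligand suited to ortho-substituted partners should join the 2,6-dimethoxyphenol to the aryl iodide, while the bromide of 5, inherently slower than iodide and deactivated by its para phenoxide, is kept for later.

Step 4
Reactants: 7 2,4,6-trimethoxyphenol and 6 dimer bromide
Product: 8 methylated A–C trimer with ring C C2 oxygen as methoxymethyl ether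
Conditions: CuI (20 mol%), picolinic acid (40 mol%), K3PO4, DMSO, 100 °C
Reagents that add atoms: none
Why: Ullmann diaryl ether synthesis between a 2,6-disubstituted phenol and an aryl bromide without ortho substituents should form the ring A–ring B ether, the acetal being stable to phosphate base.

Step 5
Reactants: 8 methylated A–C trimer methoxymethyl ether
Product: 9 methylated A–C trimer phenol (free OH at ring C C2)
Conditions: HCl (cat.), MeOH/THF, 50 °C
Reagents that add atoms: none
Why: Acid-catalysed acetal methanolysis removes the methoxymethyl group and leaves aryl methyl and diaryl ethers untouched.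

Step 6
Reactants: 9 methylated A–C trimer phenol and 6 dimer bromide
Product: 10 methylated A–E pentamer with ring E C2 oxygen as methoxymethyl ether
Conditions: CuI (20 mol%), picolinic acid (40 mol%), K3PO4, DMSO, 100 °C
Reagents that add atoms: none
Why: A second Ullmann etherification of the same kind, now with the ring C phenol as nucleophile and the unhindered bromide of 6 as electrophile, adds rings D and E in one operation.

Step 7
Reactants: 10 methylated A–E pentamer methoxymethyl ether
Product: 11 methylated A–E pentamer phenol (free OH at ring E C2)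
Conditions: HCl (cat.), MeOH/THF, 50 °C
Reagents that add atoms: none
Why: Acetal methanolysis as in step 5 frees the ring E hydroxyl.

Step 8
Reactants: 11 methylated A–E pentamer phenol and 12 trichloroethylene
Product: 13 methylated A–E pentamer (E)-1,2-dichlorovinyl ether at ring E C2–O
Conditions: K2CO3, DMF, 70 °C
Reagents that add atoms: trichloroethylene (compound 12), ClC=C(Cl)Cl
Why: Base converts trichloroethylene into dichloroacetylene, to which the phenoxide adds in anti fashion (nucleophilic vinylation), a slim linear electrophile that the crowded ring E oxygen can reach.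

Step 9
Reactants: 13 methylated A–E pentamer (E)-1,2-dichlorovinyl ether
Product: 16 methylated A–E pentamer ethynyl ether (ring E C2–O–C≡CH), via chloroethynyl ether 14 (not isolated), via lithium acetylide 15 (not isolated)
Conditions: n-BuLi (2.5 equiv), THF, −78 to −40 °C; then H2O, −78 °C
Reagents that add atoms: none
Why: Dehydrochlorination to the chloroalkyne, chlorine–lithium exchange and protonation is the standard conversion of 1,2-dichlorovinyl ethers into terminal ynol ethers, and at −78 °C the methoxyarenes are not lithiated.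

Step 10
Reactants: 17 3,4,5-trimethoxyphenol
Product: 18 5-(benzyloxy)-1,2,3-trimethoxybenzene
Conditions: BnBr, K2CO3, DMF, rt
Reagents that add atoms: benzyl bromide, BrCc1ccccc1
Why: Williamson etherification puts a benzyl group, orthogonal to the acetal of dimer 6, on the oxygen that becomes ring G C1–O.

Step 11
Reactants: 18 5-(benzyloxy)-1,2,3-trimethoxybenzene
Product: 20 6-(benzyloxy)-2,3,4-trimethoxybenzaldehyde, via iminium chloride 19 (not isolated)
Conditions: POCl3, DMF, 0 to 60 °C; then aq. NaOAc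
Reagents that add atoms: N,N-dimethylformamide, CN(C)C=O; water, O
Why: Vilsmeier–Haack formylation attacks the only free ring positions, which are equivalent and activated by ortho and para oxygens, so a single aldehyde results after hydrolysis.

Step 12
Reactants: 20 6-(benzyloxy)-2,3,4-trimethoxybenzaldehyde
Product: 22 6-(benzyloxy)-2,3,4-trimethoxyphenol, via aryl formate 21 (not isolated)
Conditions: mCPBA, CH2Cl2, 0 °C to rt; then K2CO3, MeOH, rt
Reagents that add atoms: mCPBA, OOC(=O)c1cccc(Cl)c1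
Why: Baeyer–Villiger oxidation of the electron-rich aldehyde (Dakin-type) proceeds by aryl migration to the formate, whose methanolysis frees the phenol that becomes ring G C2–O.

Step 13
Reactants: 22 6-(benzyloxy)-2,3,4-trimethoxyphenol and 6 dimer bromide
Product: 23 methylated G–I trimer with ring G C1 oxygen benzylated and ring I C2 oxygen as methoxymethyl ether
Conditions: CuI (20 mol%), picolinic acid (40 mol%), K3PO4, DMSO, 100 °C
Reagents that add atoms: none
Why: Ullmann etherification of this 2,6-dioxygenated phenol with the unhindered bromide of 6 forms the ring G–ring H ether and brings in ring I at once, both protecting groups being base-stable.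

Step 14
Reactants: 23 methylated G–I trimer (benzyl and methoxymethyl ethers)
Product: 24 methylated G–I trimer phenol (ring G C1 oxygen benzylated, free OH at ring I C2)
Conditions: HCl (cat.), MeOH/THF, 50 °C
Reagents that add atoms: none
Why: Acetal methanolysis unmasks only ring I's C2 hydroxyl because a benzyl ether is stable to dilute acid.

Step 15
Reactants: 24 methylated G–I trimer phenol and 25 5-bromo-1,2,3-trimethoxybenzene
Product: 26 methylated G–J tetramer with ring G C1 oxygen benzylated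
Conditions: CuI (20 mol%), picolinic acid (40 mol%), K3PO4, DMSO, 100 °C
Reagents that add atoms: none
Why: Ullmann etherification with an aryl bromide free of ortho substituents caps the chain with ring J.

Step 16
Reactants: 26 methylated G–J tetramer benzyl ether
Product: 27 methylated G–J tetramer phenol (free OH at ring G C1)
Conditions: H2 (1 atm), 10% Pd/C, EtOAc/MeOH, rt
Reagents that add atoms: none
Why: Hydrogenolysis cleaves only the benzylic C–O bond, since no aryl halide remains and aryl methyl and diaryl ethers are inert.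

Step 17
Reactants: 27 methylated G–J tetramer phenol and 28 bromoacetic acid
Product: 29 2-(G–J aryloxy)acetic acid
Conditions: NaH (2.5 equiv), THF/DMF, 0 to 60 °C; then 1 M HCl
Reagents that add atoms: bromoacetic acid (compound 28), OC(=O)CBr
Why: Williamson alkylation of the sodium phenoxide by sodium bromoacetate gives the aryloxyacetic acid directly and so hangs the future F C4 and F C5 on ring G's oxygen.

Step 18
Reactants: 29 2-(G–J aryloxy)acetic acid and 30 ethoxyacetylene
Product: 33 racemic 4-(G–J aryloxy)-3-ethoxycyclobut-2-en-1-one, via acid chloride 31 (not isolated), via aryloxyketene 32 (not isolated)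
Conditions: 1-chloro-N,N,2-trimethylprop-1-en-1-amine (1.05 equiv), CH2Cl2, 0 °C to rt; then slow addition to Et3N and ethoxyacetylene (5 equiv), CH2Cl2, 0 °C to rt
Reagents that add atoms: ethoxyacetylene (compound 30), CCOC#C
Why: The α-chloroenamine makes the acid chloride without acid or excess acylating agent (sparing the electron-rich rings), Et3N dehydrochlorinates it to the aryloxyketene, and a ketene–ynol ether [2+2] cycloaddition, in which the nucleophilic CH of ethoxyacetylene bonds to the ketene carbonyl carbon, gives the 3-ethoxycyclobutenone, whose C4 stereocentre forms without control (racemic) and is destroyed in step 19.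

Step 19
Reactants: 33 racemic 4-(G–J aryloxy)-3-ethoxycyclobut-2-en-1-one and 16 methylated A–E pentamer ethynyl ether
Product: 38 decamer phenol with ring F as 3-ethoxy-5-hydroxy-1,4-bis(aryloxy)benzene (all other oxygens methylated), via vinylketene 34 (not isolated), via vinylcyclobutenone 35 (not isolated), via dienylketene 36 (not isolated), via cyclohexadienone 37 (not isolated)
Conditions: 16 (1.3 equiv), toluene (0.5 M), argon, 80 then 110 °C; then K2CO3, MeOH, rt
Reagents that add atoms: none
Why: Thermal 4π electrocyclic opening of 33, with the aryloxy group rotating outward, gives vinylketene 34, whose ketene C=C adds across the alkyne of 16 in a [2+2] cycloaddition to vinylcyclobutenone 35; a second 4π opening gives dienylketene 36, 6π electrocyclization gives cyclohexadienone 37 and enolization gives phenol 38. The closest known reaction type is the Danheiser benzannulation of cyclobutenones with alkoxy- and silyloxyalkynes, here with an aryl ynol ether as the alkyne. Ring F is closed by 6π electrocyclization (forming F C4–C5) after the [2+2] step has made F C1–C2 and F C5–C6, and the four-membered ring of 35 is closed by [2+2] cycloaddition and opened again. No stereocentre remains, since the sp3 carbons of 35 and 37 are racemic and vanish on aromatization. The one regiochemistry needed is secured by the oxygen-polarized alkyne, whose CH terminus bonds to the ketene carbonyl carbon so that ring E's oxygen ends para to ring G's oxygen and meta to the new hydroxyl, and outward rotation of the aryloxy group leaves hydrogen as the inward substituent for ring closure. The feature exploited is ring F's 1,4-bis(aryloxy)-3,5-dioxygenation, both ether oxygens being attached to rings E and G before ring F exists; an excess of 16 and a basic methanol wash (to cleave any ester formed between 38 and 34) are built in.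

Step 20
Reactants: 38 decamer phenol with ethoxy and hydroxy on ring F
Product: 39 CNP0255890.0 (the fully deprotected decamer)
Conditions: BBr3 (3 equiv per ether), CH2Cl2, −78 °C to rt; MeOH then H2O, 0 °C, argon; degassed reversed-phase chromatography
Reagents that add atoms: none
Why: Lewis acid-mediated ether cleavage, in which bromide attacks the alkyl carbon of each boron-complexed ether, removes every methyl group and the ethyl group while the diaryl ether bonds offer no carbon open to SN2 attack, and work-up under argon guards the trihydroxylated rings against oxidation.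

Compound list

1 | 2,3,4-trimethoxyphenol | COc1ccc(O)c(OC)c1OC | starting material
2 | 1,2,3-trimethoxy-4-(methoxymethoxy)benzene | COCOc1ccc(OC)c(OC)c1OC | intermediate
3 | [3,4,5-trimethoxy-2-(methoxymethoxy)phenyl]lithium | [Li]c1cc(OC)c(OC)c(OC)c1OCOC | intermediate
4 | 1-iodo-3,4,5-trimethoxy-2-(methoxymethoxy)benzene | COCOc1c(I)cc(OC)c(OC)c1OC | intermediate
5 | 4-bromo-2,6-dimethoxyphenol | COc1cc(Br)cc(OC)c1O | starting material
6 | dimer bromide, 5-bromo-1,3-dimethoxy-2-[3,4,5-trimethoxy-2-(methoxymethoxy)phenoxy]benzene | COCOc1c(Oc2c(OC)cc(Br)cc2OC)cc(OC)c(OC)c1OC | intermediate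
7 | 2,4,6-trimethoxyphenol | COc1cc(OC)c(O)c(OC)c1 | starting material
8 | methylated A–C trimer, ring C C2 oxygen as methoxymethyl ether | COc1cc(OC)c(Oc2cc(OC)c(Oc3cc(OC)c(OC)c(OC)c3OCOC)c(OC)c2)c(OC)c1 | intermediate
9 | methylated A–C trimer phenol, free OH at ring C C2 | COc1cc(OC)c(Oc2cc(OC)c(Oc3cc(OC)c(OC)c(OC)c3O)c(OC)c2)c(OC)c1 | intermediate
10 | methylated A–E pentamer, ring E C2 oxygen as methoxymethyl ether | COc1cc(OC)c(Oc2cc(OC)c(Oc3cc(OC)c(OC)c(OC)c3Oc3cc(OC)c(Oc4cc(OC)c(OC)c(OC)c4OCOC)c(OC)c3)c(OC)c2)c(OC)c1 | intermediate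
11 | methylated A–E pentamer phenol, free OH at ring E C2 | COc1cc(OC)c(Oc2cc(OC)c(Oc3cc(OC)c(OC)c(OC)c3Oc3cc(OC)c(Oc4cc(OC)c(OC)c(OC)c4O)c(OC)c3)c(OC)c2)c(OC)c1 | intermediate
12 | trichloroethylene | ClC=C(Cl)Cl | starting material
13 | methylated A–E pentamer (E)-1,2-dichlorovinyl ether | COc1cc(OC)c(Oc2cc(OC)c(Oc3cc(OC)c(OC)c(OC)c3Oc3cc(OC)c(Oc4cc(OC)c(OC)c(OC)c4O/C(Cl)=C\Cl)c(OC)c3)c(OC)c2)c(OC)c1 | intermediate
14 | methylated A–E pentamer chloroethynyl ether | COc1cc(OC)c(Oc2cc(OC)c(Oc3cc(OC)c(OC)c(OC)c3Oc3cc(OC)c(Oc4cc(OC)c(OC)c(OC)c4OC#CCl)c(OC)c3)c(OC)c2)c(OC)c1 | intermediate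
15 | lithium acetylide of the A–E pentamer ynol ether | COc1cc(OC)c(Oc2cc(OC)c(Oc3cc(OC)c(OC)c(OC)c3Oc3cc(OC)c(Oc4cc(OC)c(OC)c(OC)c4OC#C[Li])c(OC)c3)c(OC)c2)c(OC)c1 | intermediate
16 | methylated A–E pentamer ethynyl ether | COc1cc(OC)c(Oc2cc(OC)c(Oc3cc(OC)c(OC)c(OC)c3Oc3cc(OC)c(Oc4cc(OC)c(OC)c(OC)c4OC#C)c(OC)c3)c(OC)c2)c(OC)c1 | intermediate
17 | 3,4,5-trimethoxyphenol | COc1cc(O)cc(OC)c1OC | starting material
18 | 5-(benzyloxy)-1,2,3-trimethoxybenzene | COc1cc(OCc2ccccc2)cc(OC)c1OC | intermediate
19 | N-{[6-(benzyloxy)-2,3,4-trimethoxyphenyl]methylidene}-N-methylmethanaminium chloride | C[N+](C)=Cc1c(OCc2ccccc2)cc(OC)c(OC)c1OC.[Cl-] | intermediate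
20 | 6-(benzyloxy)-2,3,4-trimethoxybenzaldehyde | COc1cc(OCc2ccccc2)c(C=O)c(OC)c1OC | intermediate
21 | 6-(benzyloxy)-2,3,4-trimethoxyphenyl formate | O=COc1c(OCc2ccccc2)cc(OC)c(OC)c1OC | intermediate
22 | 6-(benzyloxy)-2,3,4-trimethoxyphenol | COc1cc(OCc2ccccc2)c(O)c(OC)c1OC | intermediate
23 | methylated G–I trimer, ring G C1 oxygen benzylated, ring I C2 oxygen as methoxymethyl ether | c1ccccc1COc1cc(OC)c(OC)c(OC)c1Oc1cc(OC)c(Oc2cc(OC)c(OC)c(OC)c2OCOC)c(OC)c1 | intermediate
24 | methylated G–I trimer phenol, ring G C1 oxygen benzylated, free OH at ring I C2 | c1ccccc1COc1cc(OC)c(OC)c(OC)c1Oc1cc(OC)c(Oc2cc(OC)c(OC)c(OC)c2O)c(OC)c1 | intermediate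
25 | 5-bromo-1,2,3-trimethoxybenzene | COc1cc(Br)cc(OC)c1OC | starting material
26 | methylated G–J tetramer, ring G C1 oxygen benzylated | c1ccccc1COc1cc(OC)c(OC)c(OC)c1Oc1cc(OC)c(Oc2cc(OC)c(OC)c(OC)c2Oc2cc(OC)c(OC)c(OC)c2)c(OC)c1 | intermediate
27 | methylated G–J tetramer phenol, free OH at ring G C1 | Oc1cc(OC)c(OC)c(OC)c1Oc1cc(OC)c(Oc2cc(OC)c(OC)c(OC)c2Oc2cc(OC)c(OC)c(OC)c2)c(OC)c1 | intermediate
28 | bromoacetic acid | OC(=O)CBr | starting material
29 | 2-(G–J aryloxy)acetic acid | OC(=O)COc1cc(OC)c(OC)c(OC)c1Oc1cc(OC)c(Oc2cc(OC)c(OC)c(OC)c2Oc2cc(OC)c(OC)c(OC)c2)c(OC)c1 | intermediate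
30 | ethoxyacetylene | CCOC#C | starting material
31 | 2-(G–J aryloxy)acetyl chloride | ClC(=O)COc1cc(OC)c(OC)c(OC)c1Oc1cc(OC)c(Oc2cc(OC)c(OC)c(OC)c2Oc2cc(OC)c(OC)c(OC)c2)c(OC)c1 | intermediate
32 | (G–J aryloxy)ketene | O=C=COc1cc(OC)c(OC)c(OC)c1Oc1cc(OC)c(Oc2cc(OC)c(OC)c(OC)c2Oc2cc(OC)c(OC)c(OC)c2)c(OC)c1 | intermediate
33 | racemic 4-(G–J aryloxy)-3-ethoxycyclobut-2-en-1-one | CCOC1=CC(=O)C1Oc1cc(OC)c(OC)c(OC)c1Oc1cc(OC)c(Oc2cc(OC)c(OC)c(OC)c2Oc2cc(OC)c(OC)c(OC)c2)c(OC)c1 | intermediate
34 | vinylketene, (Z)-4-(G–J aryloxy)-3-ethoxybuta-1,3-dien-1-one | O=C=C/C(OCC)=C/Oc1cc(OC)c(OC)c(OC)c1Oc1cc(OC)c(Oc2cc(OC)c(OC)c(OC)c2Oc2cc(OC)c(OC)c(OC)c2)c(OC)c1 | intermediate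
35 | racemic 3-(A–E aryloxy)-4-[(Z)-2-(G–J aryloxy)-1-ethoxyethenyl]cyclobut-2-en-1-one | COc1cc(OC)c(Oc2cc(OC)c(Oc3cc(OC)c(OC)c(OC)c3Oc3cc(OC)c(Oc4cc(OC)c(OC)c(OC)c4OC4=CC(=O)C4/C(OCC)=C/Oc5cc(OC)c(OC)c(OC)c5Oc5cc(OC)c(Oc6cc(OC)c(OC)c(OC)c6Oc6cc(OC)c(OC)c(OC)c6)c(OC)c5)c(OC)c3)c(OC)c2)c(OC)c1 | intermediate
36 | dienylketene, (3E,5Z)-3-(A–E aryloxy)-5-ethoxy-6-(G–J aryloxy)hexa-1,3,5-trien-1-one | COc1cc(OC)c(Oc2cc(OC)c(Oc3cc(OC)c(OC)c(OC)c3Oc3cc(OC)c(Oc4cc(OC)c(OC)c(OC)c4O/C(C=C=O)=C/C(OCC)=C/Oc5cc(OC)c(OC)c(OC)c5Oc5cc(OC)c(Oc6cc(OC)c(OC)c(OC)c6Oc6cc(OC)c(OC)c(OC)c6)c(OC)c5)c(OC)c3)c(OC)c2)c(OC)c1 | intermediate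
37 | racemic 3-(A–E aryloxy)-5-ethoxy-6-(G–J aryloxy)cyclohexa-2,4-dien-1-one | COc1cc(OC)c(Oc2cc(OC)c(Oc3cc(OC)c(OC)c(OC)c3Oc3cc(OC)c(Oc4cc(OC)c(OC)c(OC)c4OC4=CC(=O)C(Oc5cc(OC)c(OC)c(OC)c5Oc5cc(OC)c(Oc6cc(OC)c(OC)c(OC)c6Oc6cc(OC)c(OC)c(OC)c6)c(OC)c5)C(OCC)=C4)c(OC)c3)c(OC)c2)c(OC)c1 | intermediate
38 | decamer phenol, ring F as 3-ethoxy-5-hydroxy-1,4-bis(aryloxy)benzene, all other oxygens methylated | COc1cc(OC)c(Oc2cc(OC)c(Oc3cc(OC)c(OC)c(OC)c3Oc3cc(OC)c(Oc4cc(OC)c(OC)c(OC)c4Oc4cc(OCC)c(Oc5cc(OC)c(OC)c(OC)c5Oc5cc(OC)c(Oc6cc(OC)c(OC)c(OC)c6Oc6cc(OC)c(OC)c(OC)c6)c(OC)c5)c(O)c4)c(OC)c3)c(OC)c2)c(OC)c1 | intermediate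
39 | CNP0255890.0, decamer with all twenty-six hydroxyls free (achiral) | Oc1cc(O)c(Oc2cc(O)c(Oc3cc(O)c(O)c(O)c3Oc3cc(O)c(Oc4cc(O)c(O)c(O)c4Oc4cc(O)c(Oc5cc(O)c(O)c(O)c5Oc5cc(O)c(Oc6cc(O)c(O)c(O)c6Oc6cc(O)c(O)c(O)c6)c(O)c5)c(O)c4)c(O)c3)c(O)c2)c(O)c1 | target

Total step count: 20 steps.

Longest linear sequence: 11 steps (for example steps 1, 2, 3, 13, 14, 15, 16, 17, 18, 19, 20; the branches through steps 4–9 and 10–12 are equally long).

Steps most likely to fail

1. Step 19. The vinylketene may dimerize, oligomerize or be captured by the product phenol faster than it adds to the bulky and only moderately nucleophilic aryl ynol ether, and the ynol ether may polymerize on heating, so that ring F never closes. The fallback uses only Ullmann etherification and sets out from pentamer phenol 11. Coupling with dimer bromide 6 (CuI, picolinic acid, K3PO4, DMSO, 100 °C) should give the methylated A–G heptamer methoxymethyl ether F1, and acid methanolysis the methylated A–G heptamer phenol F2. A second coupling with 6 should give the methylated A–I nonamer methoxymethyl ether F3, and methanolysis the methylated A–I nonamer phenol F4. Coupling with bromide 25 should give the fully methylated A–J decamer F5, and BBr3 cleavage of all its methyl ethers comes back to the route at target 39.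

2. Step 18. The aryloxyketene may self-condense, or the acid chloride may acylate the activated ring G position next to its oxygen, before the cycloaddition with ethoxyacetylene takes place. The fallback generates the same vinylketene without a cyclobutenone and sets out from tetramer phenol 27. Williamson alkylation with commercial ethyl (E)-4-bromo-3-ethoxybut-2-enoate (CCOC(=O)/C=C(/OCC)CBr; K2CO3, acetone) should give ethyl (E)-3-ethoxy-4-(G–J aryloxy)but-2-enoate F6. LiOH in aqueous THF should give (E)-3-ethoxy-4-(G–J aryloxy)but-2-enoic acid F7, and 1-chloro-N,N,2-trimethylprop-1-en-1-amine the (E)-3-ethoxy-4-(G–J aryloxy)but-2-enoyl chloride F8. Et3N in toluene in the presence of ynol ether 16 then removes HCl in a 1,4-sense (a known way to vinylketenes from unsaturated acid chlorides) to give vinylketene 34; the enol ether geometry is of no lasting consequence because it is lost when ring F aromatizes. Warming runs the same cascade, and the sequence rejoins the route at 38.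

3. Step 3. Selectivity for iodide over bromide may be lost, so that 5 condenses with itself or with product 6 to give oligomeric ethers, or the coupling of two ortho-substituted partners may stall. The fallback replaces the halide partner by a boron partner and sets out from acetal 2. Lithiation as in step 2 (aryllithium 3) and quenching with B(OiPr)3, then aqueous NH4Cl, should give [3,4,5-trimethoxy-2-(methoxymethoxy)phenyl]boronic acid F9. Oxidative Chan–Lam coupling of F9 with phenol 5 (Cu(OAc)2, pyridine, 4 Å molecular sieves, CH2Cl2, air, rt), under which an aryl bromide is inert, returns to the route at dimer bromide 6.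

Further compounds

F1 | step 19 | methylated A–G heptamer, ring G C2 oxygen as methoxymethyl ether | COc1cc(OC)c(Oc2cc(OC)c(Oc3cc(OC)c(OC)c(OC)c3Oc3cc(OC)c(Oc4cc(OC)c(OC)c(OC)c4Oc4cc(OC)c(Oc5cc(OC)c(OC)c(OC)c5OCOC)c(OC)c4)c(OC)c3)c(OC)c2)c(OC)c1
F2 | step 19 | methylated A–G heptamer phenol, free OH at ring G C2 | COc1cc(OC)c(Oc2cc(OC)c(Oc3cc(OC)c(OC)c(OC)c3Oc3cc(OC)c(Oc4cc(OC)c(OC)c(OC)c4Oc4cc(OC)c(Oc5cc(OC)c(OC)c(OC)c5O)c(OC)c4)c(OC)c3)c(OC)c2)c(OC)c1
F3 | step 19 | methylated A–I nonamer, ring I C2 oxygen as methoxymethyl ether | COc1cc(OC)c(Oc2cc(OC)c(Oc3cc(OC)c(OC)c(OC)c3Oc3cc(OC)c(Oc4cc(OC)c(OC)c(OC)c4Oc4cc(OC)c(Oc5cc(OC)c(OC)c(OC)c5Oc5cc(OC)c(Oc6cc(OC)c(OC)c(OC)c6OCOC)c(OC)c5)c(OC)c4)c(OC)c3)c(OC)c2)c(OC)c1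
F4 | step 19 | methylated A–I nonamer phenol, free OH at ring I C2 | COc1cc(OC)c(Oc2cc(OC)c(Oc3cc(OC)c(OC)c(OC)c3Oc3cc(OC)c(Oc4cc(OC)c(OC)c(OC)c4Oc4cc(OC)c(Oc5cc(OC)c(OC)c(OC)c5Oc5cc(OC)c(Oc6cc(OC)c(OC)c(OC)c6O)c(OC)c5)c(OC)c4)c(OC)c3)c(OC)c2)c(OC)c1
F5 | step 19 | fully methylated A–J decamer (twenty-six methyl ethers) | COc1cc(OC)c(Oc2cc(OC)c(Oc3cc(OC)c(OC)c(OC)c3Oc3cc(OC)c(Oc4cc(OC)c(OC)c(OC)c4Oc4cc(OC)c(Oc5cc(OC)c(OC)c(OC)c5Oc5cc(OC)c(Oc6cc(OC)c(OC)c(OC)c6Oc6cc(OC)c(OC)c(OC)c6)c(OC)c5)c(OC)c4)c(OC)c3)c(OC)c2)c(OC)c1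
F6 | step 18 | ethyl (E)-3-ethoxy-4-(G–J aryloxy)but-2-enoate | CCOC(=O)/C=C(/OCC)COc1cc(OC)c(OC)c(OC)c1Oc1cc(OC)c(Oc2cc(OC)c(OC)c(OC)c2Oc2cc(OC)c(OC)c(OC)c2)c(OC)c1
F7 | step 18 | (E)-3-ethoxy-4-(G–J aryloxy)but-2-enoic acid | OC(=O)/C=C(/OCC)COc1cc(OC)c(OC)c(OC)c1Oc1cc(OC)c(Oc2cc(OC)c(OC)c(OC)c2Oc2cc(OC)c(OC)c(OC)c2)c(OC)c1
F8 | step 18 | (E)-3-ethoxy-4-(G–J aryloxy)but-2-enoyl chloride | ClC(=O)/C=C(/OCC)COc1cc(OC)c(OC)c(OC)c1Oc1cc(OC)c(Oc2cc(OC)c(OC)c(OC)c2Oc2cc(OC)c(OC)c(OC)c2)c(OC)c1
F9 | step 3 | [3,4,5-trimethoxy-2-(methoxymethoxy)phenyl]boronic acid | COCOc1c(B(O)O)cc(OC)c(OC)c1OC
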